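**Retrosynthetic overview**

1. The CH2–C3 bond of the butenolide half (half A) is cut by Knoevenagel condensation and conjugate reduction, giving enol lactone 24 and aldehyde 22, which carries the saturated cis-lactone half (half B).
2. Both halves come from one racemic keto ester 12. The two cyclohexane rings are mirror images at C5/C6 (benzofuranone numbering: O1, C2, C3, C3a, C4–C7, C7a), so one reductive kinetic resolution serves both: below half conversion it turns the (4S,5S) ketone into the cis-lactone 14, beyond half conversion it leaves the (4R,5R) ketone 15 for the butenolide.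
3. Keto ester 12 comes from cyclohexenone 7 by C-alkylation, anti-selective vinyl conjugate addition (quaternary C6) and double dealkoxycarbonylation.
4. Cyclohexenone 7 comes from dimethyl 3-oxopentanedioate and a latent 3-methylidene vinyl ketone by Michael addition (C3a–C4) and Knoevenagel closure (C6–C7). The enabling feature is that in each carbocycle the O-bearing C7a sits between CH2-7 and CH-3a (an acetone-type unit), 1,3 to the quaternary C6 and 1,5 to it through C3a–C4–C5, so the ring is a masked cyclohex-2-enone (C7a = C=O, C7 = α, C6 = β).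
5. Ring order: carbocycle of both halves (step 2), lactone ring of half B (step 6), butenolide ring of half A (steps 12–14).

Key step: step 2

Remark: the SMILES is taken at face value: the two carbocycles are antipodal at the quaternary and isopropenyl-bearing carbons, while both lactone O–CH carbons are R (oxygen cis to the ring methyl in half B, trans in half A).

**Route**

Step 1
Reactants: 1 prenyl acetate; 2 acetic anhydride
Product: 3 rac-2-acetyl-3-methylbut-3-en-1-yl acetate
Conditions: ZnCl2 (0.2 equiv), CH2Cl2, 0 °C to rt
Reagents that add atoms: acetic anhydride (2), CC(=O)OC(C)=O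
Why: Ene-type Friedel–Crafts (Kondakov) acylation, in which the acylium ion adds to the less substituted alkene carbon and the tertiary cation loses a methyl proton to give the β,γ-unsaturated ketone; the new stereocentre is racemic and is planarised in step 2.

Step 2
Reactants: 3 keto acetate; 4 dimethyl 3-oxopentanedioate
Product: 7 cyclohexenone diester, via dienone 5 (not isolated), via Michael adduct 6 (not isolated)
Conditions: NaOMe (1.3 equiv), MeOH, 0 °C to rt, slow addition of 3, N2; aq NH4Cl
Reagents that add atoms: none
Why: Base-induced loss of acetic acid from 3 unmasks the cross-conjugated vinyl ketone 5, the sodium enolate of 4 adds to its CH2 terminus (Michael, the later C3a–C4 bond), and the remaining malonate-type CH2 of adduct 6 condenses with the methyl ketone with loss of water (intramolecular Knoevenagel, the later C6–C7 bond). The closest known reaction type is the Robinson/Hagemann-type Michael–Knoevenagel annulation of 3-oxoglutarates with vinyl ketones. The one ring is closed in a 6-(enolendo)-exo-trig aldol mode. The only lasting stereocentre, the isopropenyl-bearing carbon, is set by unselective protonation of the Michael enolate, and no control is wanted because both antipodes are used later; the ester-bearing ring carbon is enolisable. The step needs attack at the CH2 terminus of 5 (its only conjugate position), mono-addition, and closure by the glutarate CH2 rather than by the acetyl CH3: the doubly activated CH2 is the most nucleophilic carbon left in 6, its own ketone is enolised and so a poor acceptor, and the product is withdrawn as its stabilised enolate, which should also shield the isopropenyl group from moving into conjugation.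

Step 3
Reactants: 7 cyclohexenone diester; 8 ethyl bromoacetate
Product: 9 C1-alkylated cyclohexenone triester
Conditions: K2CO3 (1.5 equiv), acetone, rt
Reagents that add atoms: ethyl bromoacetate (8), CCOC(=O)CBr
Why: C-alkylation of the β-keto ester enolate (the most acidic C–H, between ketone and ester) by SN2 on the α-bromo ester; the new quaternary centre forms as both epimers, which converge in step 5.

Step 4
Reactants: 9 cyclohexenone triester; 10 vinylmagnesium bromide
Product: 11 4-ethenyl cyclohexanone triester
Conditions: CuBr·SMe2 (0.2 equiv), THF, −78 to −40 °C; aq NH4Cl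
Reagents that add atoms: vinylmagnesium bromide (10), C=C[Mg]Br
Why: Copper-catalysed conjugate addition to the doubly activated alkylidene β-keto ester; allylic 1,2-strain with the 4-methyl holds the neighbouring isopropenyl group pseudo-axial, so the vinyl group should enter anti to it by axial attack, giving the quaternary centre with vinyl trans and methyl cis to isopropenyl.

Step 5
Reactants: 11 cyclohexanone triester
Product: 12 racemic keto ester
Conditions: LiCl (5 equiv), H2O (3 equiv), DMSO, 150 °C
Reagents that add atoms: none
Why: Krapcho dealkoxycarbonylation, in which chloride demethylates the two β-keto methyl esters (the ethyl ester reacts far more slowly and has no β-carbonyl to drive loss of CO2); the carbon between ketone and side chain equilibrates through the enol to the equatorial epimer, with the side chain cis to the 4-methyl as needed.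

Step 6
Reactants: 12 racemic keto ester
Product: 14 cis-fused lactone, via hydroxy ester 13 (not isolated)
Conditions: (S)-2-methyl-CBS-oxazaborolidine (0.2 equiv), catecholborane (0.45 equiv), toluene, −78 °C, stopped below half conversion; MeOH; PPTS (cat.), CH2Cl2, rt; chromatography
Reagents that add atoms: none
Why: Corey–Bakshi–Shibata reduction run as a kinetic resolution: the catalyst (branched CH flank as the large group) delivers hydride to the face that leads to the 2R alcohol, which in the (1R,4S,5S) ketone is the open equatorial trajectory (the axial one is blocked by the syn-axial 4-methyl in both antipodes), so this antipode should give the axial alcohol 13 and lactonise cis, while the mismatched (1S,4R,5R) antipode reacts slowly; keeping the conversion below one half should keep the lactone enantiopure, and catecholborane at −78 °C should leave the alkenes untouched.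

Step 7
Reactants: 12 racemic keto ester
Product: 15 (1S,4R,5R)-keto ester
Conditions: (S)-2-methyl-CBS-oxazaborolidine (0.2 equiv), catecholborane (0.65 equiv), toluene, −78 °C, run beyond half conversion; MeOH; chromatography
Reagents that add atoms: none
Why: The same Corey–Bakshi–Shibata kinetic resolution on a second portion of 12, now driven past half conversion so that the fast-reacting (1R,4S,5S) antipode should be consumed completely and removed on silica as the more polar hydroxy ester, while the (1S,4R,5R) ketone, whose only open hydride trajectory is the one the catalyst disfavours, should be isolated unchanged in high enantiopurity; no stereocentre is formed.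

Step 8
Reactants: 14 cis-fused lactone; 16 N,N-dimethylmethyleneiminium iodide
Product: 19 α-methylene lactone, via Mannich base 17 (not isolated), via ammonium iodide 18 (not isolated)
Conditions: LiN(i-Pr)2 (1.1 equiv), THF, −78 °C; 16, −78 °C to rt; MeI, MeOH, rt; NaHCO3, CH2Cl2/H2O, rt
Reagents that add atoms: N,N-dimethylmethyleneiminium iodide (16), C=[N+](C)C.[I-]
Why: Mannich-type α-methylenation, in which the lactone enolate is aminomethylated, the amine is quaternised and then eliminated (E1cB) to the exocyclic alkene; the former α-centre becomes sp2.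

Step 9
Reactants: 19 α-methylene lactone; 20 1,3-dioxolane
Product: 21 dioxolanylmethyl lactone
Conditions: (Bu4N)4[W10O32] (2 mol %), MeCN/20 (1:1), 390 nm LED, rt, argon
Reagents that add atoms: 1,3-dioxolane (20), C1COCO1
Why: Decatungstate-photocatalysed hydrogen-atom abstraction from C2 of the dioxolane gives a nucleophilic acetal radical that adds to the CH2 terminus of the α-methylene lactone (Giese addition), and hydrogen back-transfer to the lactone α-radical from the convex face, opposite the cyclohexane ring, should set C3 as S with the side chain on the concave face.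

Step 10
Reactants: 21 dioxolanylmethyl lactone
Product: 22 lactone aldehyde
Conditions: PPTS (0.2 equiv), acetone/H2O (4:1), 55 °C
Reagents that add atoms: water, O
Why: Acid-catalysed acetal hydrolysis unmasks the aldehyde under conditions mild enough to leave the isopropenyl group and the lactone α-centre untouched; no stereocentre is formed.

Step 11
Reactants: 15 (1S,4R,5R)-keto ester
Product: 23 keto acid
Conditions: LiOH (3 equiv), THF/H2O, rt; 1 M HCl to pH 3
Reagents that add atoms: lithium hydroxide, [Li+].[OH-]
Why: Ester saponification; the epimerisable centre α to the ketone is erased in the next step, and the quaternary and isopropenyl-bearing centres are not touched.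

Step 12
Reactants: 23 keto acid
Product: 24 enol lactone
Conditions: Ac2O (3 equiv), NaOAc (0.5 equiv), 100 °C
Reagents that add atoms: none
Why: Enol lactonisation of the γ-keto acid through its mixed anhydride should give the tetrasubstituted ring-fusion enol lactone; any conjugated butenolide isomer formed alongside reacts through the same dienolate in step 13, and no stereocentre is formed.

Step 13
Reactants: 22 lactone aldehyde; 24 enol lactone
Product: 25 alkylidene enol lactone
Conditions: Et3N (0.2 equiv), 4 Å molecular sieves, CH2Cl2, 0 °C to rt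
Reagents that add atoms: none
Why: Knoevenagel condensation: the lactone CH2 of 24 is acidic because its anion is an aromatic 2-oxidofuran, whose α-carbon adds to the aldehyde before water is eliminated to give the cross-conjugated alkylidene lactone (E/Z mixture, inconsequential); no stereocentre is formed and triethylamine should not enolise the saturated lactone of 22.

Step 14
Reactants: 25 alkylidene enol lactone
Product: 27 target, via deconjugated lactone 26 (not isolated)
Conditions: [(Ph3P)CuH]6 (0.3 equiv), toluene, rt; aq NH4Cl; then DBU (0.1 equiv), CH2Cl2, rt, argon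
Reagents that add atoms: none
Why: Conjugate hydride transfer from the copper hydride to the exocyclic alkylidene carbon gives a copper 2-furanolate that is protonated on work-up, and DBU then equilibrates lactone 26 to the conjugated butenolide through the same dienolate, so C7a is set under thermodynamic control: the planar butenolide needs a pseudo-equatorial C–O bond, which the chair with equatorial isopropenyl offers only when oxygen is trans to the 6-methyl, i.e. 7aR.

**Compound list**

1 | 3-methylbut-2-en-1-yl acetate (prenyl acetate) | CC(C)=CCOC(C)=O | starting material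
2 | acetic anhydride | CC(=O)OC(C)=O | starting material
3 | rac-2-acetyl-3-methylbut-3-en-1-yl acetate | CC(=O)OCC(C(C)=O)C(C)=C | intermediate
4 | dimethyl 3-oxopentanedioate | COC(=O)CC(=O)CC(=O)OC | starting material
5 | 4-methyl-3-methylidenepent-4-en-2-one (formed in step 2, not isolated) | CC(=O)C(=C)C(C)=C | intermediate
6 | dimethyl 2-(2-acetyl-3-methylbut-3-en-1-yl)-3-oxopentanedioate, stereoisomer mixture (formed in step 2, not isolated) | COC(=O)CC(=O)C(C(=O)OC)CC(C(C)=C)C(C)=O | intermediate
7 | rac-dimethyl 4-methyl-2-oxo-5-(prop-1-en-2-yl)cyclohex-3-ene-1,3-dicarboxylate (C1 enolisable) | COC(=O)C1CC(C(C)=C)C(C)=C(C(=O)OC)C1=O | intermediate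
8 | ethyl bromoacetate | CCOC(=O)CBr | starting material
9 | rac-dimethyl 1-(2-ethoxy-2-oxoethyl)-4-methyl-2-oxo-5-(prop-1-en-2-yl)cyclohex-3-ene-1,3-dicarboxylate (both C1 epimers) | CCOC(=O)CC1(C(=O)OC)CC(C(C)=C)C(C)=C(C(=O)OC)C1=O | intermediate
10 | vinylmagnesium bromide | C=C[Mg]Br | starting material
11 | rac-dimethyl 4-ethenyl-1-(2-ethoxy-2-oxoethyl)-4-methyl-2-oxo-5-(prop-1-en-2-yl)cyclohexane-1,3-dicarboxylate, ethenyl trans and methyl cis to prop-1-en-2-yl (one enantiomer drawn; C1 and C3 unassigned) | CCOC(=O)CC1(C(=O)OC)C[C@@H](C(C)=C)[C@](C)(C=C)C(C(=O)OC)C1=O | intermediate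
12 | rac-ethyl 2-[4-ethenyl-4-methyl-2-oxo-5-(prop-1-en-2-yl)cyclohexyl]acetate, racemate of the (1R,4S,5S) and (1S,4R,5R) forms (the former drawn) | CCOC(=O)C[C@H]1C[C@@H](C(C)=C)[C@](C)(C=C)CC1=O | intermediate
13 | ethyl 2-[(1R,2R,4S,5S)-4-ethenyl-2-hydroxy-4-methyl-5-(prop-1-en-2-yl)cyclohexyl]acetate (formed in step 6, not isolated) | CCOC(=O)C[C@@H]1[C@H](O)C[C@@](C)(C=C)[C@H](C(=C)C)C1 | intermediate
14 | (3aR,5S,6S,7aR)-6-ethenyl-6-methyl-5-(prop-1-en-2-yl)hexahydro-1-benzofuran-2(3H)-one | O=C1O[C@@H]2C[C@@](C)(C=C)[C@H](C(=C)C)C[C@@H]2C1 | intermediate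
15 | ethyl 2-[(1S,4R,5R)-4-ethenyl-4-methyl-2-oxo-5-(prop-1-en-2-yl)cyclohexyl]acetate (slow-reacting antipode of 12, isolated in step 7) | CCOC(=O)C[C@@H]1C[C@H](C(C)=C)[C@@](C)(C=C)CC1=O | intermediate
16 | N,N-dimethylmethyleneiminium iodide | C=[N+](C)C.[I-] | starting material
17 | (3aR,5S,6S,7aR)-3-[(dimethylamino)methyl]-6-ethenyl-6-methyl-5-(prop-1-en-2-yl)hexahydro-1-benzofuran-2(3H)-one, C3 unassigned (formed in step 8, not isolated) | CN(C)CC1C(=O)O[C@@H]2C[C@@](C)(C=C)[C@H](C(=C)C)C[C@H]12 | intermediate
18 | trimethylammonium iodide of 17 (formed in step 8, not isolated) | C[N+](C)(C)CC1C(=O)O[C@@H]2C[C@@](C)(C=C)[C@H](C(=C)C)C[C@H]12.[I-] | intermediate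
19 | (3aR,5S,6S,7aR)-6-ethenyl-6-methyl-3-methylidene-5-(prop-1-en-2-yl)hexahydro-1-benzofuran-2(3H)-one | C=C1C(=O)O[C@@H]2C[C@@](C)(C=C)[C@H](C(=C)C)C[C@H]12 | intermediate
20 | 1,3-dioxolane | C1COCO1 | starting material
21 | (3S,3aR,5S,6S,7aR)-3-(1,3-dioxolan-2-ylmethyl)-6-ethenyl-6-methyl-5-(prop-1-en-2-yl)hexahydro-1-benzofuran-2(3H)-one | O1CCOC1C[C@@H]2C(=O)O[C@@H]3C[C@@](C)(C=C)[C@H](C(=C)C)C[C@H]23 | intermediate
22 | 2-[(3S,3aR,5S,6S,7aR)-6-ethenyl-6-methyl-2-oxo-5-(prop-1-en-2-yl)octahydro-1-benzofuran-3-yl]acetaldehyde | O=CC[C@@H]1C(=O)O[C@@H]2C[C@@](C)(C=C)[C@H](C(=C)C)C[C@H]12 | intermediate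
23 | 2-[(1S,4R,5R)-4-ethenyl-4-methyl-2-oxo-5-(prop-1-en-2-yl)cyclohexyl]acetic acid | OC(=O)C[C@@H]1C[C@H](C(C)=C)[C@@](C)(C=C)CC1=O | intermediate
24 | (5R,6R)-6-ethenyl-6-methyl-5-(prop-1-en-2-yl)-4,5,6,7-tetrahydro-1-benzofuran-2(3H)-one | O=C1CC2=C(O1)C[C@](C)(C=C)[C@@H](C(C)=C)C2 | intermediate
25 | (5R,6R)-6-ethenyl-3-{2-[(3S,3aR,5S,6S,7aR)-6-ethenyl-6-methyl-2-oxo-5-(prop-1-en-2-yl)octahydro-1-benzofuran-3-yl]ethylidene}-6-methyl-5-(prop-1-en-2-yl)-4,5,6,7-tetrahydro-1-benzofuran-2(3H)-one (E/Z mixture) | O=C1OC2=C(C[C@H](C(C)=C)[C@@](C)(C=C)C2)C1=CC[C@@H]3C(=O)O[C@@H]4C[C@@](C)(C=C)[C@H](C(=C)C)C[C@H]34 | intermediate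
26 | 3-alkyl analogue of 25 with a saturated CH2CH2 link and the ring-fusion enol lactone retained, C3 unassigned (formed in step 14, not isolated) | O=C1OC2=C(C[C@H](C(C)=C)[C@@](C)(C=C)C2)C1CC[C@@H]3C(=O)O[C@@H]4C[C@@](C)(C=C)[C@H](C(=C)C)C[C@H]34 | intermediate
27 | (5R,6R,7aR)-6-ethenyl-3-{2-[(3S,3aR,5S,6S,7aR)-6-ethenyl-6-methyl-2-oxo-5-(prop-1-en-2-yl)octahydro-1-benzofuran-3-yl]ethyl}-6-methyl-5-(prop-1-en-2-yl)-5,6,7,7a-tetrahydro-1-benzofuran-2(4H)-one | C=C[C@@]1(C)C[C@H]2OC(=O)C(CC[C@@H]3C(=O)O[C@@H]4C[C@@](C)(C=C)[C@H](C(=C)C)C[C@H]34)=C2C[C@@H]1C(=C)C | target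

**Step count and risks**

Total step count: 14. Longest linear sequence: 11 (steps 1–6, 8–10, 13, 14).

Steps most likely to fail:

Step 2. The transient dienone 5 may oligomerise by Diels–Alder dimerisation, or the isopropenyl double bond may migrate into conjugation, before the Michael addition takes place. The fallback inverts the polarity of the Michael step in a Hagemann-type three-component condensation that never frees 5. It sets out from 4: condensation with formaldehyde (piperidinium acetate, MeCN, 0 °C) would give dimethyl 2-methylidene-3-oxopentanedioate F1. In the same flask F1 would be trapped by the doubly activated CH2 of commercial 4-methylpent-4-en-2-one to give 6, which closes by the same Knoevenagel condensation. The route is rejoined at 7.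

Step 6. The catalyst may discriminate too weakly between the two enantiomers of 12, so that the lactone of step 6 and the recovered ketone of step 7 are both of low enantiopurity. The fallback is a classical salt resolution that sets out from 12 and replaces steps 6, 7 and 11. Saponification (LiOH, THF/H2O) would give the racemic keto acid, that is 23 and its antipode 2-[(1R,4S,5S)-4-ethenyl-4-methyl-2-oxo-5-(prop-1-en-2-yl)cyclohexyl]acetic acid F2. Fractional crystallisation with (R)-1-phenylethylamine would separate the (R)-1-phenylethylammonium salt of the (1R,4S,5S) acid F3 from the (R)-1-phenylethylammonium salt of the (1S,4R,5R) acid F4, and acidification would free F2 and 23. Reduction of F2 with LiBH(s-Bu)3 (2.2 equiv, THF, −78 °C; equatorial attack) would give 2-[(1R,2R,4S,5S)-4-ethenyl-2-hydroxy-4-methyl-5-(prop-1-en-2-yl)cyclohexyl]acetic acid F5, which lactonises on acidic work-up. The route is rejoined at 14 and at 23.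

Step 13. The aldehyde may self-aldolise, or a second lactone anion may add to the alkylidene product, faster than the clean mono-condensation. The fallback replaces condensation and reduction by an alkylation that sets out from 22 and 24. Reduction of 22 (NaBH4, MeOH, −40 °C) would give (3S,3aR,5S,6S,7aR)-6-ethenyl-3-(2-hydroxyethyl)-6-methyl-5-(prop-1-en-2-yl)hexahydro-1-benzofuran-2(3H)-one F6. Without storage, I2, PPh3 and imidazole would convert it into (3S,3aR,5S,6S,7aR)-6-ethenyl-3-(2-iodoethyl)-6-methyl-5-(prop-1-en-2-yl)hexahydro-1-benzofuran-2(3H)-one F7. The lithium 2-furanolate of 24 (LiN(SiMe3)2, THF/DMPU, −78 °C) would be alkylated at C3 by F7; the furanolate is too weak a base to enolise the saturated lactone. The route is rejoined at 26, which DBU converts into 27 as in step 14.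

Further compounds
F1 | step 2 | dimethyl 2-methylidene-3-oxopentanedioate | C=C(C(=O)OC)C(=O)CC(=O)OC
F2 | step 6 | 2-[(1R,4S,5S)-4-ethenyl-4-methyl-2-oxo-5-(prop-1-en-2-yl)cyclohexyl]acetic acid | OC(=O)C[C@H]1C[C@@H](C(C)=C)[C@](C)(C=C)CC1=O
F3 | step 6 | (R)-1-phenylethylammonium salt of the (1R,4S,5S) acid | [O-]C(=O)C[C@H]1C[C@@H](C(C)=C)[C@](C)(C=C)CC1=O.C[C@@H]([NH3+])c1ccccc1
F4 | step 6 | (R)-1-phenylethylammonium salt of the (1S,4R,5R) acid | [O-]C(=O)C[C@@H]1C[C@H](C(C)=C)[C@@](C)(C=C)CC1=O.C[C@@H]([NH3+])c1ccccc1
F5 | step 6 | 2-[(1R,2R,4S,5S)-4-ethenyl-2-hydroxy-4-methyl-5-(prop-1-en-2-yl)cyclohexyl]acetic acid | OC(=O)C[C@@H]1[C@H](O)C[C@@](C)(C=C)[C@H](C(=C)C)C1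
F6 | step 13 | (3S,3aR,5S,6S,7aR)-6-ethenyl-3-(2-hydroxyethyl)-6-methyl-5-(prop-1-en-2-yl)hexahydro-1-benzofuran-2(3H)-one | OCC[C@@H]1C(=O)O[C@@H]2C[C@@](C)(C=C)[C@H](C(=C)C)C[C@H]12
F7 | step 13 | (3S,3aR,5S,6S,7aR)-6-ethenyl-3-(2-iodoethyl)-6-methyl-5-(prop-1-en-2-yl)hexahydro-1-benzofuran-2(3H)-one | ICC[C@@H]1C(=O)O[C@@H]2C[C@@](C)(C=C)[C@H](C(=C)C)C[C@H]12
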